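The pitfall with these two flasks was to give every reading the same trust, when one small number carried most of the answer.

| setting | green | ochre | delta | epsilon |
|---|---|---|---|---|
| free monomer | 0.37 M | 0.59 M | 0.50 M | 0.30 M |
| initiator | 2.5 mol% | 2.5 mol% | 2.5 mol% | 2.5 mol% |
| temperature | 5 °C | 30 °C |  |  |
| remark | run made earlier | run made earlier | at 50 °C until 15 h, from then on at 10 °C | at 50 °C throughout |
| time |  |  | 3.0 d | 3.0 d |

| run | time / d | monomer in chains / % | uncatalysed product / % |
|---|---|---|---|
| green | 1.67 | 2 | 0 |
| green | 4.00 | 2 | 3 |
| green | 8.00 | 7 | 3 |
| green | 20.0 | 31 | 3 |
| ochre | 0.625 | 22 | 5 |
| ochre | 2.50 | 68 | 12 |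
| ochre | 3.00 | 73 | 13 |
| ochre | 5.00 | 84 | 15 |

(standard deviation of a reading: 1.5 percentage points)

- the flask that ends with the higher share of monomer in chains in all that became monomer in chains or uncatalysed product, or "neither" when 2 percentage points or less lies between them (delta / epsilon / neither)
- share of monomer in chains in all that became monomer in chains or uncatalysed product, delta
- share of monomer in chains in all that became monomer in chains or uncatalysed product, epsilon

- the numbers in the tables scatter with a standard deviation of 1.5 percentage points
- where the amount of free monomer changes, what is given in equivalents or mol% on it follows

I worked with one quantity, the split per molar, a selectivity factor: monomer in chains over uncatalysed product at a run's last reading, divided by c(free monomer) charged. The division was my assumption: at a fixed loading c(initiator) follows the charge, so I let the chain route gain on the uncatalysed route in step with that charge. On a reciprocal temperature scale, the way from ochre to 50 °C is 0.689 of the way from green to ochre.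

First I asked what each number could do. Working with the fraction left, I carried the loss of free monomer from both runs to 50 °C, and by this estimate delta kept roughly 5.92% at 15 h, which was the portion of the charge I left for the cold stretch of delta. One standard deviation moved the split at 50 °C by a factor 1.03 on ochre's chains, 1.17 on ochre's uncatalysed product and 1.32 on green's uncatalysed product, the largest. That reading of 3% at 20.0 d was the one that had to be sound.

The runs gave 27.9 /M for green and 9.49 /M for ochre, hence a split at 50 °C of 4.51 /M. Multiplied by each charge, the ratio r gave the share r/(1+r): 69.3% for delta and 57.5% for epsilon, a gap of 12 percentage points, wider than the margin.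

The forecast chose delta, with 69% for delta and 56% for epsilon, holding that “Delta is about 95% consumed by 15 h”, and my epsilon stood higher than its figure.

The simulation gave delta, with 69.2% for delta and 55.8% for epsilon, from these steps:

    free monomer + initiator → living end + monomer in chains (k = 0.0150 /M/min, Ea = 88.0 kJ/mol)
    free monomer + living end → monomer in chains + living end, rate k2*[living end]*[free monomer] (k = 0.290 /M/min, Ea = 67.0 kJ/mol)
    2 living end → dead end (k = 0.0740 /M/min, Ea = 56.0 kJ/mol)
    free monomer → uncatalysed product (k = 8.50 × 10⁻⁴ /min, Ea = 106 kJ/mol)
    (constants at 50 °C)

Delta's share reads back as a split of 4.49 /M. A neighbour of delta with 0.20 M of free monomer at the same loading was the further case: my split times that charge gave a ratio of 0.902, a share of 47.4%. That flask gave 45.4%, and at its end 21% of its free monomer was still there.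

All runs are simulated with made-up constants; scatter was added.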